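**Retrosynthetic overview**

1. Target 19 ⇐ global desilylation of silyl enol ether 18 ⇐ ring C closed through the C4–C4a bond from the open-chain ynol silyl ether 17. In 17, C4 is carried at the alkyne oxidation level (C3≡C4–OSi) as a latent ketenium (acylium) ion, so the energy stored in the ynol ether, not a stoichiometric activator or a strong base, pays for the bond.
2. Enabling feature: in ring A, C4a is ortho to O1 and para to the C7 oxygen (resorcinol pattern), which makes it the most nucleophilic and least hindered ortho carbon. The O1–C2–C3–C4 chain holds C4 at six-membered-ring distance from it.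
3. 17 ⇐ terminal alkyne 14 (acetylide → ynolate → O-silylation). The C2–O1 bond ⇐ Mitsunobu inversion of propargylic alcohol 11 with phenol 13. The C2 stereocentre ⇐ catalytic asymmetric alkynylation of aldehyde 8.
4. Aldehyde 8 ⇐ 3-bromo-4-hydroxybenzaldehyde by iodination, O-methylation, iodide-selective Heck reaction, Stille prenylation and silylation.
5. Ring order: rings A and B are bought as arenes; ring C is the only ring made, and it is made last (step 11).

Key step: step 11

Remark: the sense of induction of the ProPhenol ligand with this aryl aldehyde is assumed to follow the simple aryl aldehyde series; the antipode that gives (S)-10 is the one used.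

Abbreviations: flavanone locants (O1, C2, C3, C4, C4a, C8, C8a) are used for the corresponding atoms of all intermediates. ArB = 4-methoxy-3-(3-methylbut-2-en-1-yl)-5-[(E)-3-methyl-3-(triethylsilyloxy)but-1-en-1-yl]phenyl.

**Route**

Step 1
Reactants: 1 3-bromo-4-hydroxybenzaldehyde
Product: 2 3-bromo-4-hydroxy-5-iodobenzaldehyde
Conditions: NIS (1.05 equiv), TsOH·H2O (10 mol %), MeCN, rt
Reagents that add atoms: N-iodosuccinimide, O=C1CCC(=O)N1I
Why: Electrophilic aromatic iodination; the free phenol directs to its only open ortho position, and the aldehyde and bromine leave no competing site.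

Step 2
Reactants: 2 3-bromo-4-hydroxy-5-iodobenzaldehyde
Product: 3 3-bromo-5-iodo-4-methoxybenzaldehyde
Conditions: MeI, K2CO3, DMF, rt
Reagents that add atoms: iodomethane, CI
Why: Williamson O-methylation of the acidic, doubly ortho-halogenated phenoxide should proceed cleanly because no other nucleophilic site is present.

Step 3
Reactants: 3 3-bromo-5-iodo-4-methoxybenzaldehyde; 4 2-methylbut-3-en-2-ol
Product: 5 3-bromo-5-[(E)-3-hydroxy-3-methylbut-1-en-1-yl]-4-methoxybenzaldehyde
Conditions: Pd(OAc)2 (3 mol %), n-Bu4NCl, NaHCO3, DMF, 60 °C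
Reagents that add atoms: none
Why: Heck reaction; zerovalent palladium inserts into the C–I bond much faster than into the C–Br bond under ligand-free conditions, and β-hydride elimination can only occur towards the ring, so the (E)-styrene with the tertiary carbinol intact should result.

Step 4
Reactants: 5 3-bromo-5-[(E)-3-hydroxy-3-methylbut-1-en-1-yl]-4-methoxybenzaldehyde; 6 tributyl(3-methylbut-2-en-1-yl)stannane
Product: 7 3-[(E)-3-hydroxy-3-methylbut-1-en-1-yl]-4-methoxy-5-(3-methylbut-2-en-1-yl)benzaldehyde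
Conditions: Pd(PPh3)4 (5 mol %), DMF, 90 °C
Reagents that add atoms: none
Why: Stille coupling of the remaining aryl bromide; reductive elimination from the η3-prenyl palladium intermediate at its less substituted terminus should give the linear prenyl arene, and the neutral conditions spare the aldehyde and the tertiary alcohol.

Step 5
Reactants: 7 3-[(E)-3-hydroxy-3-methylbut-1-en-1-yl]-4-methoxy-5-(3-methylbut-2-en-1-yl)benzaldehyde
Product: 8 4-methoxy-3-(3-methylbut-2-en-1-yl)-5-[(E)-3-methyl-3-(triethylsilyloxy)but-1-en-1-yl]benzaldehyde (ArB–CHO)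
Conditions: TESOTf, 2,6-lutidine, CH2Cl2, −78 → 0 °C
Reagents that add atoms: triethylsilyl trifluoromethanesulfonate, CC[Si](CC)(CC)OS(=O)(=O)C(F)(F)F
Why: Silylation of the hindered tertiary alcohol with a silyl triflate, so that the carbinol survives Me2Zn, n-BuLi and the acid of the key step; the non-enolisable aldehyde is inert.

Step 6
Reactants: 8 ArB–CHO; 9 ethynyltrimethylsilane
Product: 10 (S)-1-(ArB)-3-(trimethylsilyl)prop-2-yn-1-ol
Conditions: Me2Zn, ProPhenol ligand (10 mol %, antipode giving the (S)-carbinol), Ph3P=O (20 mol %), PhMe, 4 °C; aq NH4Cl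
Reagents that add atoms: none
Why: Catalytic asymmetric alkynylation of an aryl aldehyde by an alkynylzinc species; the chiral dinuclear zinc–ProPhenol catalyst delivers the alkynyl group to one aldehyde face and so sets the carbinol stereocentre (the future C2, inverted later) under catalyst control.

Step 7
Reactants: 10 (S)-1-(ArB)-3-(trimethylsilyl)prop-2-yn-1-ol
Product: 11 (R)-1-(ArB)prop-2-yn-1-ol
Conditions: K2CO3 (0.2 equiv), MeOH, 0 °C
Reagents that add atoms: none
Why: Methoxide-catalysed protodesilylation of the alkynylsilane; the hindered tertiary triethylsilyl ether should resist these conditions, and the stereocentre is untouched (the descriptor changes only because the CIP rank of the alkynyl group drops).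

Step 8
Reactants: 12 resorcinol
Product: 13 3-(triisopropylsilyloxy)phenol
Conditions: TIPSCl (1 equiv), 12 (3 equiv), imidazole, DMF, 0 °C → rt
Reagents that add atoms: chlorotriisopropylsilane, CC(C)[Si](Cl)(C(C)C)C(C)C
Why: Monosilylation of a symmetrical diol, pushed towards the mono-ether by excess resorcinol, which is removed by aqueous wash.

Step 9
Reactants: 11 (R)-1-(ArB)prop-2-yn-1-ol; 13 3-(triisopropylsilyloxy)phenol
Product: 14 (S)-triisopropyl{3-[1-(ArB)prop-2-yn-1-yloxy]phenoxy}silane
Conditions: PPh3, DIAD, PhMe, 0 °C → rt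
Reagents that add atoms: none
Why: Mitsunobu etherification; the phenol displaces the activated secondary carbinol by SN2 with inversion, fixing the C2–O1 bond in the (S) configuration, and because no enolisable carbonyl is present the dehydration typical of β-hydroxy carbonyl substrates cannot occur.

Step 10
Reactants: 14 (S)-triisopropyl{3-[1-(ArB)prop-2-yn-1-yloxy]phenoxy}silane
Product: 17 (R)-triisopropyl{[3-(ArB)-3-[3-(triisopropylsilyloxy)phenoxy]prop-1-yn-1-yl]oxy}silane, via lithium acetylide 15 (not isolated), via lithium ynolate 16 (not isolated)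
Conditions: n-BuLi, THF, −78 °C; then LiOOt-Bu (from t-BuOOH and LiN(SiMe3)2), −78 → 0 °C; then TIPSOTf, −78 → 0 °C; filtration through Et3N-deactivated silica
Reagents that add atoms: lithium tert-butyl peroxide, [Li+].CC(C)(C)O[O-]; triisopropylsilyl trifluoromethanesulfonate, CC(C)[Si](C(C)C)(C(C)C)OS(=O)(=O)C(F)(F)F
Why: Oxidation of a lithium acetylide to a lithium ynolate by oxygen transfer from the lithium peroxide, then O-silylation with a bulky silyl triflate, the standard route from terminal alkynes to 1-siloxy-1-alkynes; the stereocentre is not involved (the descriptor changes with the CIP rank of the alkynyl group).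

Step 11
Reactants: 17 (R)-triisopropyl{[3-(ArB)-3-[3-(triisopropylsilyloxy)phenoxy]prop-1-yn-1-yl]oxy}silane
Product: 18 (S)-2-(ArB)-4,7-bis(triisopropylsilyloxy)-2H-chromene
Conditions: HNTf2 (10 mol %), CH2Cl2, −78 °C; Et3N quench
Reagents that add atoms: none
Why: Catalytic HNTf2 should protonate the ynol silyl ether at C3 to give a silyl ketenium ion whose C4 is an acylium-grade electrophile; ring A attacks through C4a, and loss of the C4a proton regenerates the acid and leaves the silyl enol ether. The closest known reaction type is the Brønsted-acid-promoted carbocyclisation of arene-tethered 1-siloxy-1-alkynes to tetralone silyl enol ethers. Ring C closes in a 6-endo-dig Friedel–Crafts mode (ring O1–C2–C3–C4–C4a–C8a). No stereocentre is formed, and C2 should keep its configuration because no base is present (no C3 enolate, no retro-oxa-Michael opening), because C-protonation of the ynol ether is expected to be faster than ionisation of the C2–O1 bond, and because the enol ether product cannot epimerise at C2. The step needs regioselectivity for C4a over C8, secured by C4a being para to the C7 silyloxy group and by the triisopropylsilyl group shielding C8, and chemoselectivity over ring B and the side-chain alkenes, secured by the higher basicity of the ynol ether carbon, the six-membered transition state, the low temperature and the amine quench.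

Step 12
Reactants: 18 (S)-2-(ArB)-4,7-bis(triisopropylsilyloxy)-2H-chromene
Product: 19 (2S)-7-hydroxy-2-{3-[(E)-3-hydroxy-3-methylbut-1-en-1-yl]-4-methoxy-5-(3-methylbut-2-en-1-yl)phenyl}-2,3-dihydro-4H-chromen-4-one
Conditions: TBAF, AcOH (1:1, 4 equiv), THF, 0 °C → rt
Reagents that add atoms: none
Why: Fluoride-mediated cleavage of the three Si–O bonds under acetic acid buffering; the C4 enolate should be protonated at once to the ketone, so opening of ring C and loss of the C2 configuration are avoided.

**Compound list**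

1 | 3-bromo-4-hydroxybenzaldehyde | Oc1ccc(C=O)cc1Br | starting material
2 | 3-bromo-4-hydroxy-5-iodobenzaldehyde | Oc1c(I)cc(C=O)cc1Br | intermediate
3 | 3-bromo-5-iodo-4-methoxybenzaldehyde | COc1c(I)cc(C=O)cc1Br | intermediate
4 | 2-methylbut-3-en-2-ol | C=CC(C)(C)O | starting material
5 | 3-bromo-5-[(E)-3-hydroxy-3-methylbut-1-en-1-yl]-4-methoxybenzaldehyde | COc1c(/C=C/C(C)(C)O)cc(C=O)cc1Br | intermediate
6 | tributyl(3-methylbut-2-en-1-yl)stannane | CCCC[Sn](CCCC)(CCCC)CC=C(C)C | starting material
7 | 3-[(E)-3-hydroxy-3-methylbut-1-en-1-yl]-4-methoxy-5-(3-methylbut-2-en-1-yl)benzaldehyde | COc1c(/C=C/C(C)(C)O)cc(C=O)cc1CC=C(C)C | intermediate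
8 | 4-methoxy-3-(3-methylbut-2-en-1-yl)-5-[(E)-3-methyl-3-(triethylsilyloxy)but-1-en-1-yl]benzaldehyde (ArB–CHO) | COc1c(/C=C/C(C)(C)O[Si](CC)(CC)CC)cc(C=O)cc1CC=C(C)C | intermediate
9 | ethynyltrimethylsilane | C#C[Si](C)(C)C | starting material
10 | (S)-1-(ArB)-3-(trimethylsilyl)prop-2-yn-1-ol | COc1c(/C=C/C(C)(C)O[Si](CC)(CC)CC)cc([C@H](O)C#C[Si](C)(C)C)cc1CC=C(C)C | intermediate
11 | (R)-1-(ArB)prop-2-yn-1-ol (same spatial arrangement as 10) | COc1c(/C=C/C(C)(C)O[Si](CC)(CC)CC)cc([C@H](O)C#C)cc1CC=C(C)C | intermediate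
12 | resorcinol (benzene-1,3-diol) | Oc1cccc(O)c1 | starting material
13 | 3-(triisopropylsilyloxy)phenol | Oc1cccc(O[Si](C(C)C)(C(C)C)C(C)C)c1 | intermediate
14 | (S)-triisopropyl{3-[1-(ArB)prop-2-yn-1-yloxy]phenoxy}silane | COc1c(/C=C/C(C)(C)O[Si](CC)(CC)CC)cc([C@@H](Oc2cccc(O[Si](C(C)C)(C(C)C)C(C)C)c2)C#C)cc1CC=C(C)C | intermediate
15 | lithium acetylide of 14, lithium 3-(ArB)-3-[3-(triisopropylsilyloxy)phenoxy]prop-1-yn-1-ide (spatial arrangement as in 14) | COc1c(/C=C/C(C)(C)O[Si](CC)(CC)CC)cc([C@@H](Oc2cccc(O[Si](C(C)C)(C(C)C)C(C)C)c2)C#C[Li])cc1CC=C(C)C | intermediate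
16 | lithium ynolate, lithium 3-(ArB)-3-[3-(triisopropylsilyloxy)phenoxy]prop-1-yn-1-olate (spatial arrangement as in 14) | COc1c(/C=C/C(C)(C)O[Si](CC)(CC)CC)cc([C@@H](Oc2cccc(O[Si](C(C)C)(C(C)C)C(C)C)c2)C#CO[Li])cc1CC=C(C)C | intermediate
17 | (R)-triisopropyl{[3-(ArB)-3-[3-(triisopropylsilyloxy)phenoxy]prop-1-yn-1-yl]oxy}silane (ynol silyl ether, spatial arrangement as in 14) | COc1c(/C=C/C(C)(C)O[Si](CC)(CC)CC)cc([C@@H](Oc2cccc(O[Si](C(C)C)(C(C)C)C(C)C)c2)C#CO[Si](C(C)C)(C(C)C)C(C)C)cc1CC=C(C)C | intermediate
18 | (S)-2-(ArB)-4,7-bis(triisopropylsilyloxy)-2H-chromene | COc1c(/C=C/C(C)(C)O[Si](CC)(CC)CC)cc([C@@H]2C=C(O[Si](C(C)C)(C(C)C)C(C)C)c3ccc(O[Si](C(C)C)(C(C)C)C(C)C)cc3O2)cc1CC=C(C)C | intermediate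
19 | (2S)-7-hydroxy-2-{3-[(E)-3-hydroxy-3-methylbut-1-en-1-yl]-4-methoxy-5-(3-methylbut-2-en-1-yl)phenyl}-2,3-dihydro-4H-chromen-4-one | COc1c(/C=C/C(C)(C)O)cc([C@@H]2CC(=O)c3ccc(O)cc3O2)cc1CC=C(C)C | target

**Step count and risks**

Total steps: 12. Longest linear sequence: 11 steps (steps 1–7 and 9–12; step 8 is the one-step side branch).

Steps most likely to fail:

(i) Key step 11. Acid-induced ionisation of the C2–O1 bond (erosion of configuration) or of the tertiary allylic silyl ether (elimination to a diene) may compete with C-protonation of the ynol ether, and the ketenium ion may oligomerise or close at C8. The fallback sets out from 8 and comes back at 19; it installs the acyl level first and closes ring C by an anionic Parham cyclisation.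
- Aldol addition of the lithium enolate of N-methoxy-N-methylacetamide to 8 would give racemic 3-hydroxy-N-methoxy-N-methyl-3-(ArB)propanamide F1.
- Dess–Martin oxidation would give the β-keto Weinreb amide F2.
- Noyori transfer hydrogenation ([RuCl(p-cymene)((R,R)-TsDPEN)], HCO2Na, aqueous MeOH) should give (R)-3-hydroxy-N-methoxy-N-methyl-3-(ArB)propanamide F3.
- Commercial 4-bromoresorcinol would be silylated at its less hindered hydroxyl (TIPSCl, imidazole) to 2-bromo-5-(triisopropylsilyloxy)phenol F4.
- Mitsunobu coupling of F3 with F4 (inversion) would give the (S)-β-aryloxy Weinreb amide F5.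
- Bromine–lithium exchange (t-BuLi, THF, −90 °C) and attack of the aryllithium on the amide carbonyl, expected to outrun C3 deprotonation at this temperature, would give after work-up (S)-2-(ArB)-7-(triisopropylsilyloxy)chroman-4-one F6.
- TBAF/AcOH as in step 12 then gives 19.

(ii) Step 10. The lithium ynolate may expel the aryloxide from C2 (fragmentation to a cumulenone), or silylation may occur at carbon instead of oxygen, and the ynol silyl ether may decompose on handling. The fallback sets out from 14 and comes back at 19; it uses an ynamide as the latent acylium in place of the ynol silyl ether and so avoids the ynolate.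
- Bromination of the alkyne (NBS, AgNO3 cat., acetone) would give the bromoalkyne F7.
- Copper-catalysed amidation (CuSO4·5H2O, 1,10-phenanthroline, K3PO4, N-methyl-4-toluenesulfonamide, PhMe, 70 °C) would give the N-methyl-N-tosyl ynamide F8.
- Acid-catalysed keteniminium cyclisation of the arene onto the ynamide (HNTf2 cat., CH2Cl2, −40 °C) would give (S)-2-(ArB)-4-[methyl(tosyl)amino]-7-(triisopropylsilyloxy)-2H-chromene F9.
- Hydrolysis of the ene-sulfonamide (TsOH·H2O, wet THF) would give the protected flavanone F6 of the first fallback, which is desilylated to 19.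

(iii) Step 9. Partial SN1 ionisation of the oxyphosphonium ion at the electron-rich benzylic propargylic carbon may erode the enantiomeric purity. The fallback sets out from 8 and comes back at 14; it replaces the alkynylation–Mitsunobu pair by a catalytic enantioselective etherification of a racemic ester.
- Addition of ethynylmagnesium bromide to 8 would give racemic 1-(ArB)prop-2-yn-1-ol F10.
- Acylation with pentafluorobenzoyl chloride (Et3N, DMAP) would give the racemic pentafluorobenzoate F11.
- Copper–pybox-catalysed enantioselective propargylic etherification with phenol 13 (CuOTf·0.5C6H6, Ph-pybox enantiomer giving the (S)-ether, i-Pr2NEt), which proceeds through a copper allenylidene, should give (S)-14 directly.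

**Further compounds**

F1 | step 11 | racemic 3-hydroxy-N-methoxy-N-methyl-3-(ArB)propanamide | COc1c(/C=C/C(C)(C)O[Si](CC)(CC)CC)cc(C(O)CC(=O)N(C)OC)cc1CC=C(C)C
F2 | step 11 | N-methoxy-N-methyl-3-oxo-3-(ArB)propanamide | COc1c(/C=C/C(C)(C)O[Si](CC)(CC)CC)cc(C(=O)CC(=O)N(C)OC)cc1CC=C(C)C
F3 | step 11 | (R)-3-hydroxy-N-methoxy-N-methyl-3-(ArB)propanamide | COc1c(/C=C/C(C)(C)O[Si](CC)(CC)CC)cc([C@H](O)CC(=O)N(C)OC)cc1CC=C(C)C
F4 | step 11 | 2-bromo-5-(triisopropylsilyloxy)phenol | Oc1cc(O[Si](C(C)C)(C(C)C)C(C)C)ccc1Br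
F5 | step 11 | (S)-3-[2-bromo-5-(triisopropylsilyloxy)phenoxy]-N-methoxy-N-methyl-3-(ArB)propanamide | COc1c(/C=C/C(C)(C)O[Si](CC)(CC)CC)cc([C@@H](Oc2cc(O[Si](C(C)C)(C(C)C)C(C)C)ccc2Br)CC(=O)N(C)OC)cc1CC=C(C)C
F6 | step 11 | (S)-2-(ArB)-7-(triisopropylsilyloxy)chroman-4-one | COc1c(/C=C/C(C)(C)O[Si](CC)(CC)CC)cc([C@@H]2CC(=O)c3ccc(O[Si](C(C)C)(C(C)C)C(C)C)cc3O2)cc1CC=C(C)C
F7 | step 10 | {3-[3-bromo-1-(ArB)prop-2-yn-1-yloxy]phenoxy}triisopropylsilane (spatial arrangement as in 14) | COc1c(/C=C/C(C)(C)O[Si](CC)(CC)CC)cc([C@@H](Oc2cccc(O[Si](C(C)C)(C(C)C)C(C)C)c2)C#CBr)cc1CC=C(C)C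
F8 | step 10 | N-methyl-N-{3-(ArB)-3-[3-(triisopropylsilyloxy)phenoxy]prop-1-yn-1-yl}-4-toluenesulfonamide (spatial arrangement as in 14) | COc1c(/C=C/C(C)(C)O[Si](CC)(CC)CC)cc([C@@H](Oc2cccc(O[Si](C(C)C)(C(C)C)C(C)C)c2)C#CN(C)S(=O)(=O)c3ccc(C)cc3)cc1CC=C(C)C
F9 | step 10 | (S)-2-(ArB)-4-[methyl(tosyl)amino]-7-(triisopropylsilyloxy)-2H-chromene | COc1c(/C=C/C(C)(C)O[Si](CC)(CC)CC)cc([C@@H]2C=C(N(C)S(=O)(=O)c4ccc(C)cc4)c3ccc(O[Si](C(C)C)(C(C)C)C(C)C)cc3O2)cc1CC=C(C)C
F10 | step 9 | racemic 1-(ArB)prop-2-yn-1-ol | COc1c(/C=C/C(C)(C)O[Si](CC)(CC)CC)cc(C(O)C#C)cc1CC=C(C)C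
F11 | step 9 | racemic 1-(ArB)prop-2-yn-1-yl pentafluorobenzoate | COc1c(/C=C/C(C)(C)O[Si](CC)(CC)CC)cc(C(OC(=O)c2c(F)c(F)c(F)c(F)c2F)C#C)cc1CC=C(C)C
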